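**Plan**
1. Numbering used below (longipinane): C1 ketone, C2 CH2, C3 CH(CH3), cyclobutane C4–C5–C11–C10 (C4 on C3, C5 on C6, C11 on C1, C10 quaternary), C6 C(CH3)2, C7 and C9 the acyloxy carbons, C8 CH2; methyls C12/C13 on C6, C14 on C10, C15 on C3.
2. Cuts: both ester C–O bonds; C3–C15 (cuprate on the C2=C3 enone); C7–C8 (Claisen closure of the seven-membered ring); C8–C9 and C10–C14 (MeLi and MeI on a ketene); C10–C11 (Wolff ring contraction, C9 having been a ring carbonyl bonded to C11); C3–C4 (radical ring closure); C1–C11 and C5–C6 (aldol and Mukaiyama–Michael).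
3. Enabling feature: C9 bears oxygen and sits on C10, so C9/C10 can be read as carbonyl and α-carbon of a cyclopent-2-enone C9–C10–C4–C5–C11; there C4 is the enone β-carbon, and a radical at C3 on the C11 side chain reaches it 6-exo to close the ring C1–C2–C3–C4–C5–C11.
4. Forward: five-membered ring from the bought enone → six-membered ring (bicyclo[3.2.1]octanone) → cyclobutane by ring contraction (bicyclo[3.1.1]heptane) → seven-membered ring → diol, esters, C15.
5. Stereochemistry: the (R)-silyloxy carbon of the enone directs C5 and C11 and is then erased; the tether fixes C4; C10 is methylated on the face away from the C6 arm; C9 by oxazaborolidine control, C7 by hydroxyl-directed anti reduction; C3 by cuprate attack anti to C14.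

Key step: step 5

Remark: C1, formed as a carbinol in step 2 and oxidised in step 13, is expected as a mixture of both configurations and is carried as such; names and SMILES leave it open. TBS = tert-butyldimethylsilyl.

**Step 1**
Reactants: 1 acrolein
Product: 2 3-bromopropanal
Conditions: HBr (anhydrous), CH2Cl2, −20 °C; solution used directly
Reagents that add atoms: hydrogen bromide, Br
Why: 1,4-addition of HBr to the enal (conjugate hydrohalogenation) puts bromine on the β-carbon and gives the β-bromo aldehyde, which is used at once because it is labile.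

**Step 2**
Reactants: 2 3-bromopropanal; 3 (R)-4-(tert-butyldimethylsilyloxy)cyclopent-2-en-1-one; 4 1-methoxy-2-methyl-1-(trimethylsilyloxy)prop-1-ene
Product: 6 methyl 2-[2-(3-bromo-1-hydroxypropyl)-5-(TBS-oxy)-3-oxocyclopentyl]-2-methylpropanoate (ring 1,2-trans and 1,5-trans), via enol silane 5 (not isolated)
Conditions: 3, 4, HgI2 (cat.), CH2Cl2, −78 → −20 °C; then 2, TiCl4, −78 °C; H2O
Reagents that add atoms: none
Why: Mukaiyama–Michael addition anti to the silyloxy group of 3 sets C5, and the enol silane 5 then undergoes a TiCl4-mediated Mukaiyama aldol with 2 anti to the new C5 arm, which sets C11 (all-trans ring); C1 is not controlled.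

**Step 3**
Reactants: 6 methyl 2-[2-(3-bromo-1-hydroxypropyl)-5-(TBS-oxy)-3-oxocyclopentyl]-2-methylpropanoate
Product: 7 methyl 2-[2-[3-bromo-1-(TBS-oxy)propyl]-5-(TBS-oxy)-3-oxocyclopentyl]-2-methylpropanoate
Conditions: TBSOTf, 2,6-lutidine, CH2Cl2, −78 → 0 °C
Reagents that add atoms: tert-butyldimethylsilyl trifluoromethanesulfonate, CC(C)(C)[Si](C)(C)OS(=O)(=O)C(F)(F)F
Why: Silylation of the aldol hydroxyl with a silyl triflate and a hindered base blocks retro-aldol and dehydration of the side chain in the next step.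

**Step 4**
Reactants: 7 methyl 2-[2-[3-bromo-1-(TBS-oxy)propyl]-5-(TBS-oxy)-3-oxocyclopentyl]-2-methylpropanoate
Product: 8 methyl 2-[5-[3-bromo-1-(TBS-oxy)propyl]-4-oxocyclopent-2-en-1-yl]-2-methylpropanoate (1,5-trans)
Conditions: DBU, CH2Cl2, 0 °C, short reaction time
Reagents that add atoms: none
Why: E1cB β-elimination of the ring silyloxy group through the unhindered CH2 enolate gives the conjugated cyclopentenone (C9=O, C10=C4), whereas loss of the side-chain silyl ether would need the hindered methine enolate and give an exocyclic alkene.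

**Step 5**
Reactants: 8 methyl 2-[5-[3-bromo-1-(TBS-oxy)propyl]-4-oxocyclopent-2-en-1-yl]-2-methylpropanoate
Product: 9 methyl 2-[2-(TBS-oxy)-7-oxobicyclo[3.2.1]octan-8-yl]-2-methylpropanoate (ester arm on C8 syn to the C6–C7 bridge)
Conditions: Bu3SnH (slow addition), 2,2'-azobis(isobutyronitrile) (cat.), benzene, 80 °C, high dilution
Reagents that add atoms: none
Why: Bu3Sn• abstracts the bromine atom of 8, the primary C3 radical adds to the enone β-carbon C4, and the α-keto radical at C10 takes hydrogen from Bu3SnH and carries the chain. The closest known reaction type is the tin hydride mediated Giese-type cyclization of ω-bromoalkyl cycloalkenones to bridged bicyclic ketones. One ring closes, the cyclohexane C1–C2–C3–C4–C5–C11 of the target, in the 6-exo-trig mode (C10 stays outside it), which turns the cyclopentenone into a bicyclo[3.2.1]octan-7-one. The one new stereocenter, C4, is set by the tether: the chain on C11 can reach C4 only on the ring face it occupies, while the C5 arm placed trans in step 2 stands on the other face, so H4 and H11 become the cis bridgehead hydrogens required. The step needs ring closure to outrun direct reduction of the radical and 1,5-hydrogen transfer from C5–H; the polarity match of a nucleophilic alkyl radical with the electron-poor β-carbon and slow addition of Bu3SnH at high dilution should secure this.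

**Step 6**
Reactants: 9 methyl 2-[2-(TBS-oxy)-7-oxobicyclo[3.2.1]octan-8-yl]-2-methylpropanoate
Product: 11 methyl 2-[6-diazo-2-(TBS-oxy)-7-oxobicyclo[3.2.1]octan-8-yl]-2-methylpropanoate, via trifluoroacetyl ketone 10 (not isolated)
Conditions: LiN(SiMe3)2, THF, −78 °C; CF3CO2CH2CF3; aq. HCl; then 4-acetamidobenzenesulfonyl azide, Et3N, H2O, MeCN, 25 °C
Reagents that add atoms: 4-acetamidobenzenesulfonyl azide, CC(=O)Nc1ccc(cc1)S(=O)(=O)N=[N+]=[N-]
Why: Detrifluoroacetylative (Regitz-type) diazo transfer; the ketone can enolise only toward C10 because C11 is a bridgehead, and at −78 °C trifluoroacetylation of the enolate should be faster than attack on the hindered ester.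

**Step 7**
Reactants: 11 methyl 2-[6-diazo-2-(TBS-oxy)-7-oxobicyclo[3.2.1]octan-8-yl]-2-methylpropanoate
Product: 14 methyl 2-[6-acetyl-2-(TBS-oxy)-6-methylbicyclo[3.1.1]heptan-7-yl]-2-methylpropanoate (acetyl and ester arm on the inner faces toward each other, 6-methyl syn to the C2–C4 bridge), via ketene 12 (not isolated), via lithium enolate 13 (not isolated)
Conditions: hν (Hg lamp, Pyrex filter), THF, −78 °C; then MeLi, −78 °C; then MeI, DMPU, −78 → −20 °C
Reagents that add atoms: methyllithium, [Li]C; iodomethane, CI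
Why: In the photochemical Wolff rearrangement C11 migrates from C9 to the carbene carbon C10 with retention, contracting the five-membered ring to the cyclobutane ketene 12; MeLi adds to the ketene carbonyl (organolithium addition to a ketene), and the tetrasubstituted enolate 13 is C-methylated on the face opposite the C6 arm, which sets C10 with C14 syn to the C1–C3 bridge.

**Step 8**
Reactants: 14 methyl 2-[6-acetyl-2-(TBS-oxy)-6-methylbicyclo[3.1.1]heptan-7-yl]-2-methylpropanoate
Product: 15 1-(TBS-oxy)-15-norlongipinane-7,9-dione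
Conditions: LiN(SiMe3)2 (2 equiv), THF, −78 → 25 °C; aq. HCl
Reagents that add atoms: none
Why: Intramolecular Claisen (Dieckmann-type) condensation of the methyl ketone enolate (C8) onto the methyl ester (C7) closes the seven-membered ring, driven by deprotonation of the β-diketone formed.

**Step 9**
Reactants: 15 1-(TBS-oxy)-15-norlongipinane-7,9-dione
Product: 16 (9R)-9-hydroxy-1-(TBS-oxy)-15-norlongipinan-7-one
Conditions: (S)-1-methyl-3,3-diphenyltetrahydro-1H,3H-pyrrolo[1,2-c][1,3,2]oxazaborole, BH3·SMe2 (limiting), THF, −40 °C; MeOH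
Reagents that add atoms: none
Why: Corey–Bakshi–Shibata reduction: the (S)-oxazaborolidine distinguishes the quaternary C10 flank from the C8 methylene and should give the (9R) alcohol under reagent control; the C9 carbonyl is the less shielded one, and any C7-reduced regioisomer would carry the same sense (7R) and converge in step 10.

**Step 10**
Reactants: 16 (9R)-9-hydroxy-1-(TBS-oxy)-15-norlongipinan-7-one
Product: 17 (7R,9R)-1-(TBS-oxy)-15-norlongipinane-7,9-diol
Conditions: Me4NBH(OAc)3, MeCN/AcOH, −20 °C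
Reagents that add atoms: none
Why: Evans–Saksena reduction: hydride is delivered intramolecularly from the C9 alkoxyborohydride to the C7 ketone through a chair-like six-membered transition state, giving the 1,3-anti diol.

**Step 11**
Reactants: 17 (7R,9R)-1-(TBS-oxy)-15-norlongipinane-7,9-diol; 18 angelic acid
Product: 20 (7R,9R)-7,9-bis(angeloyloxy)-1-(TBS-oxy)-15-norlongipinane, via mixed anhydride 19 (not isolated)
Conditions: 18 (3 equiv), 2,4,6-trichlorobenzoyl chloride (3 equiv), Et3N, toluene, 25 °C; then 17 (1 equiv), 80 °C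
Reagents that add atoms: angelic acid (second equivalent), C/C=C(/C)C(=O)O
Why: Yamaguchi-type esterification in which each of the two hindered secondary hydroxyls takes one angeloyl group from one molecule of mixed anhydride 19, so that two equivalents of 18 end up in 20, and the absence of a nucleophilic catalyst avoids Z to E isomerisation of the angelate.

**Step 12**
Reactants: 20 (7R,9R)-7,9-bis(angeloyloxy)-1-(TBS-oxy)-15-norlongipinane
Product: 21 (7R,9R)-7,9-bis(angeloyloxy)-15-norlongipinan-1-ol
Conditions: HF·pyridine, THF, 0 → 25 °C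
Reagents that add atoms: none
Why: Fluoride-mediated cleavage of the secondary silyl ether; the enoate esters are inert to buffered HF·pyridine.

**Step 13**
Reactants: 21 (7R,9R)-7,9-bis(angeloyloxy)-15-norlongipinan-1-ol
Product: 23 (7R,9R)-7,9-bis(angeloyloxy)-15-norlongipin-2-en-1-one, via saturated ketone 22 (not isolated)
Conditions: IBX (excess), 4-methoxypyridine N-oxide, DMSO, 25–40 °C
Reagents that add atoms: none
Why: IBX oxidises the alcohol to ketone 22 and then dehydrogenates it through its enol (IBX ketone dehydrogenation); this can only occur toward C2–C3 because C11 is a bridgehead.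

**Step 14**
Reactants: 23 (7R,9R)-7,9-bis(angeloyloxy)-15-norlongipin-2-en-1-one
Product: 24 (7R,9R)-7,9-bis(angeloyloxy)longipinan-1-one (target)
Conditions: Me2CuLi (from CuI and MeLi), Et2O, −78 °C; aq. NH4Cl
Reagents that add atoms: lithium dimethylcuprate, [Li+].C[Cu-]C
Why: Conjugate addition of the Gilman cuprate to the bicyclo[3.1.1]heptenone: methyl enters C3 from the face of the C5 bridge (which turns only a hydrogen toward the enone) and anti to the C10 bridge whose methyl C14 shields the other face; the α,β-disubstituted angelates are far poorer acceptors than the strained enone.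

**Compound list**
1 | acrolein | C=CC=O | starting material
2 | 3-bromopropanal | O=CCCBr | intermediate
3 | (R)-4-(tert-butyldimethylsilyloxy)cyclopent-2-en-1-one | O=C1C[C@@H](O[Si](C)(C)C(C)(C)C)C=C1 | starting material
4 | 1-methoxy-2-methyl-1-(trimethylsilyloxy)prop-1-ene | COC(O[Si](C)(C)C)=C(C)C | starting material
5 | methyl 2-[5-(TBS-oxy)-3-(trimethylsilyloxy)cyclopent-2-en-1-yl]-2-methylpropanoate, 1,5-trans | C[Si](C)(C)OC1=C[C@@H](C(C)(C)C(=O)OC)[C@H](O[Si](C)(C)C(C)(C)C)C1 | intermediate
6 | methyl 2-[2-(3-bromo-1-hydroxypropyl)-5-(TBS-oxy)-3-oxocyclopentyl]-2-methylpropanoate, 1,2-trans, 1,5-trans, carbinol epimers | O=C1C[C@@H](O[Si](C)(C)C(C)(C)C)[C@@H]([C@H]1C(O)CCBr)C(C)(C)C(=O)OC | intermediate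
7 | methyl 2-[2-[3-bromo-1-(TBS-oxy)propyl]-5-(TBS-oxy)-3-oxocyclopentyl]-2-methylpropanoate | O=C1C[C@@H](O[Si](C)(C)C(C)(C)C)[C@@H]([C@H]1C(O[Si](C)(C)C(C)(C)C)CCBr)C(C)(C)C(=O)OC | intermediate
8 | methyl 2-[5-[3-bromo-1-(TBS-oxy)propyl]-4-oxocyclopent-2-en-1-yl]-2-methylpropanoate, 1,5-trans | O=C1C=C[C@@H]([C@H]1C(O[Si](C)(C)C(C)(C)C)CCBr)C(C)(C)C(=O)OC | intermediate
9 | methyl 2-[2-(TBS-oxy)-7-oxobicyclo[3.2.1]octan-8-yl]-2-methylpropanoate, arm syn to the C6–C7 bridge | O=C1C[C@@H]2[C@@H]([C@H]1C(O[Si](C)(C)C(C)(C)C)CC2)C(C)(C)C(=O)OC | intermediate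
10 | 6-(trifluoroacetyl) derivative of 9 (enolised β-diketone, C6 open) | O=C1C(C(=O)C(F)(F)F)[C@@H]2[C@@H]([C@H]1C(O[Si](C)(C)C(C)(C)C)CC2)C(C)(C)C(=O)OC | intermediate
11 | methyl 2-[6-diazo-2-(TBS-oxy)-7-oxobicyclo[3.2.1]octan-8-yl]-2-methylpropanoate | O=C1C(=[N+]=[N-])[C@@H]2[C@@H]([C@H]1C(O[Si](C)(C)C(C)(C)C)CC2)C(C)(C)C(=O)OC | intermediate
12 | methyl 2-[2-(TBS-oxy)-6-(oxomethylidene)bicyclo[3.1.1]heptan-7-yl]-2-methylpropanoate (ketene) | O=C=C1[C@@H]2[C@@H]([C@H]1C(O[Si](C)(C)C(C)(C)C)CC2)C(C)(C)C(=O)OC | intermediate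
13 | lithium 1-[7-(1-methoxy-2-methyl-1-oxopropan-2-yl)-2-(TBS-oxy)bicyclo[3.1.1]heptan-6-ylidene]ethanolate | [Li]OC(C)=C1[C@@H]2[C@@H]([C@H]1C(O[Si](C)(C)C(C)(C)C)CC2)C(C)(C)C(=O)OC | intermediate
14 | methyl 2-[6-acetyl-2-(TBS-oxy)-6-methylbicyclo[3.1.1]heptan-7-yl]-2-methylpropanoate, acetyl and arm inner, 6-methyl syn to the C2–C4 bridge | CC(=O)[C@]1(C)[C@@H]2[C@@H]([C@H]1C(O[Si](C)(C)C(C)(C)C)CC2)C(C)(C)C(=O)OC | intermediate
15 | 1-(TBS-oxy)-15-norlongipinane-7,9-dione | O=C1CC(=O)[C@]2(C)[C@@H]3[C@@H]([C@H]2C(O[Si](C)(C)C(C)(C)C)CC3)C1(C)C | intermediate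
16 | (9R)-9-hydroxy-1-(TBS-oxy)-15-norlongipinan-7-one | O=C1C[C@@H](O)[C@]2(C)[C@@H]3[C@@H]([C@H]2C(O[Si](C)(C)C(C)(C)C)CC3)C1(C)C | intermediate
17 | (7R,9R)-1-(TBS-oxy)-15-norlongipinane-7,9-diol | O[C@@H]1C[C@@H](O)[C@]2(C)[C@@H]3[C@@H]([C@H]2C(O[Si](C)(C)C(C)(C)C)CC3)C1(C)C | intermediate
18 | angelic acid, (Z)-2-methylbut-2-enoic acid | C/C=C(/C)C(=O)O | starting material
19 | angelic 2,4,6-trichlorobenzoic anhydride | C/C=C(/C)C(=O)OC(=O)c1c(Cl)cc(Cl)cc1Cl | intermediate
20 | (7R,9R)-7,9-bis(angeloyloxy)-1-(TBS-oxy)-15-norlongipinane | C/C=C(/C)C(=O)O[C@@H]1C[C@@H](OC(=O)/C(C)=C\C)[C@]2(C)[C@@H]3[C@@H]([C@H]2C(O[Si](C)(C)C(C)(C)C)CC3)C1(C)C | intermediate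
21 | (7R,9R)-7,9-bis(angeloyloxy)-15-norlongipinan-1-ol | C/C=C(/C)C(=O)O[C@@H]1C[C@@H](OC(=O)/C(C)=C\C)[C@]2(C)[C@@H]3[C@@H]([C@H]2C(O)CC3)C1(C)C | intermediate
22 | (7R,9R)-7,9-bis(angeloyloxy)-15-norlongipinan-1-one | C/C=C(/C)C(=O)O[C@@H]1C[C@@H](OC(=O)/C(C)=C\C)[C@]2(C)[C@@H]3[C@@H]([C@H]2C(=O)CC3)C1(C)C | intermediate
23 | (7R,9R)-7,9-bis(angeloyloxy)-15-norlongipin-2-en-1-one | C/C=C(/C)C(=O)O[C@@H]1C[C@@H](OC(=O)/C(C)=C\C)[C@]2(C)[C@@H]3[C@@H]([C@H]2C(=O)C=C3)C1(C)C | intermediate
24 | (7R,9R)-7,9-bis(angeloyloxy)longipinan-1-one | C/C=C(/C)C(=O)O[C@@H]1C[C@@H](OC(=O)/C(C)=C\C)[C@]2(C)[C@@H]3[C@@H]([C@H]2C(=O)C[C@H]3C)C1(C)C | target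

**Step count and risks**
Total steps: 14. Longest linear sequence: 14 steps (1 → 2 → 6 → … → 24); 13 from enone 3.

Step 7. The ketene may be lost to dimerisation or stray nucleophiles before MeLi is added, MeLi may also attack the ester, and proton transfer between enolate and product ketone may spoil the methylation. Fallback, setting out from 11 and rejoining at 14: Wolff rearrangement in aqueous THF should give the ring-contracted carboxylic acid F1. Dianion formation (LiN(iPr)2, 2 equiv) and methylation with MeI on the same open face should give the α-methyl acid F2. Oxalyl chloride converts it to the acid chloride F3, and Me2CuLi at −78 °C turns the acid chloride into methyl ketone 14 while leaving the methyl ester alone.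

Step 9. Hydride delivery may show poor facial selectivity on this hindered, enolisable β-diketone, and over-reduction or boron enolate formation may compete. Fallback, setting out from 15 and rejoining at 16: mono-reduction with substoichiometric NaBH4 in MeOH at −40 °C should give 16 together with its C9 epimer, the (9S)-hydroxy ketone F4. The two diastereomers are separated by chromatography, and F4 is reoxidised to 15 with Dess–Martin periodinane and recycled.

Step 5. The primary radical may be reduced before it cyclises, or may undergo 1,5-hydrogen transfer from C5–H, so that ring closure is incomplete. Fallback by polar closure, setting out from 8 and rejoining at 9: displacement of bromide with PhSO2Na in DMF gives the sulfone enone F5. Deprotonation α to sulfur (LiN(SiMe3)2, THF, −78 °C) and intramolecular 6-exo Michael addition to C4 should give the 3-phenylsulfonyl bicyclic ketone F6. Reductive desulfonylation (sodium amalgam Na(Hg), Na2HPO4, MeOH) then gives 9.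

**Further compounds**
F1 | step 7 | 7-(1-methoxy-2-methyl-1-oxopropan-2-yl)-2-(TBS-oxy)bicyclo[3.1.1]heptane-6-carboxylic acid (C6 open) | OC(=O)C1[C@@H]2[C@@H]([C@H]1C(O[Si](C)(C)C(C)(C)C)CC2)C(C)(C)C(=O)OC
F2 | step 7 | 7-(1-methoxy-2-methyl-1-oxopropan-2-yl)-6-methyl-2-(TBS-oxy)bicyclo[3.1.1]heptane-6-carboxylic acid | OC(=O)[C@]1(C)[C@@H]2[C@@H]([C@H]1C(O[Si](C)(C)C(C)(C)C)CC2)C(C)(C)C(=O)OC
F3 | step 7 | acid chloride of F2 | ClC(=O)[C@]1(C)[C@@H]2[C@@H]([C@H]1C(O[Si](C)(C)C(C)(C)C)CC2)C(C)(C)C(=O)OC
F4 | step 9 | (9S)-9-hydroxy-1-(TBS-oxy)-15-norlongipinan-7-one | O=C1C[C@H](O)[C@]2(C)[C@@H]3[C@@H]([C@H]2C(O[Si](C)(C)C(C)(C)C)CC3)C1(C)C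
F5 | step 5 | methyl 2-[5-[3-(phenylsulfonyl)-1-(TBS-oxy)propyl]-4-oxocyclopent-2-en-1-yl]-2-methylpropanoate | O=C1C=C[C@@H]([C@H]1C(O[Si](C)(C)C(C)(C)C)CCS(=O)(=O)c2ccccc2)C(C)(C)C(=O)OC
F6 | step 5 | methyl 2-[4-(phenylsulfonyl)-2-(TBS-oxy)-7-oxobicyclo[3.2.1]octan-8-yl]-2-methylpropanoate (C4 open) | O=C1C[C@@H]2[C@@H]([C@H]1C(O[Si](C)(C)C(C)(C)C)CC2S(=O)(=O)c3ccccc3)C(C)(C)C(=O)OC
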